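The flavonol is cut back to ring A, where C8a (bearing O1) and C8 (bearing the 2-methylbut-3-en-2-yl group) are neighbours and C8 is flanked by the oxygenated C7. Both bonds, C8a–O and C8–C(quaternary), are to be made in one operation: the oxygen of prenyl 4-methoxybenzyl ether adds to a 3,5-bis(methoxymethoxy)benzyne and the resulting aryl anion takes the prenyl γ-carbon. The precursor is an ortho-silyl aryl triflate made from phloroglucinol through an easily cleaved N-isopropyl carbamate. Oxidative removal of the 4-methoxybenzyl group then frees O1 alone, so ring C is built on the correct oxygen by ortho-formylation, chalcone formation and Algar–Flynn–Oyamada oxidation.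

Key step: step 6

Remark on the chemistry: the target is achiral; the stereocenters of compounds 19, 23 and 24 are transient, so these compounds are racemic and their configuration is of no consequence. Ring positions are named by flavone numbering (O1, C2, C3, C4, C4a, C5 to C8, C8a).

Step 1
Reactants: 1 phloroglucinol
Product: 2 3,5-bis(methoxymethoxy)phenol
Conditions: MOMCl (2.0 equiv), i-Pr2NEt, DMF, 0 °C → rt
Reagents that add atoms: chloromethyl methyl ether, COCCl
Why: Williamson-type O-alkylation with the chloromethyl ether; two equivalents on the threefold-symmetric triol should give the bis-acetal as the main component of a statistical mixture, separable by chromatography from the mono- and tris-acetals.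

Step 2
Reactants: 2 3,5-bis(methoxymethoxy)phenol
Product: 3 3,5-bis(methoxymethoxy)phenyl N-isopropylcarbamate
Conditions: i-PrNCO, Et3N (cat.), CH2Cl2, rt
Reagents that add atoms: isopropyl isocyanate, CC(C)N=C=O
Why: Amine-catalysed addition of the phenol to the isocyanate (carbamoylation) installs an N–H carbamate that directs metalation and can later be removed by base alone.

Step 3
Reactants: 3 3,5-bis(methoxymethoxy)phenyl N-isopropylcarbamate
Product: 7 3,5-bis(methoxymethoxy)-2-(trimethylsilyl)phenyl N-isopropylcarbamate, via N-silyl carbamate 4 (not isolated), via aryllithium 5 (not isolated), via N-silyl arylsilane 6 (not isolated)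
Conditions: TBSOTf, TMEDA, Et2O, 0 °C → rt; n-BuLi, TMEDA, –78 °C; Me3SiCl, –78 °C → rt; aq NH4Cl
Reagents that add atoms: chlorotrimethylsilane, C[Si](C)(C)Cl (tert-butyldimethylsilyl trifluoromethanesulfonate, CC(C)(C)[Si](C)(C)OS(=O)(=O)C(F)(F)F, and n-butyllithium, [Li]CCCC, add atoms only to intermediates 4 to 6)
Why: Directed ortho-metalation of the Snieckus–Hoppe type: in situ N-silylation masks the N–H, the carbamate (the strongest director present) and the neighbouring methoxymethoxy group jointly acidify C2–H (C2 and C6 are equivalent), the aryllithium is silylated and the N-silyl group is hydrolysed during the mild, non-acidic work-up.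

Step 4
Reactants: 7 3,5-bis(methoxymethoxy)-2-(trimethylsilyl)phenyl N-isopropylcarbamate
Product: 9 3,5-bis(methoxymethoxy)-2-(trimethylsilyl)phenyl trifluoromethanesulfonate, via silylphenol 8 (not isolated)
Conditions: Et2NH, DBU, MeCN, 40 °C; then PhNTf2, rt
Reagents that add atoms: N-phenylbis(trifluoromethanesulfonimide), O=S(=O)(N(c1ccccc1)S(=O)(=O)C(F)(F)F)C(F)(F)F
Why: E1cB cleavage of the N-monosubstituted carbamate (the amidine base removes N–H, phenoxide leaves, diethylamine scavenges isopropyl isocyanate as a urea) followed by O-sulfonylation of the phenoxide in the same pot avoids the acid or hydride that could protodesilylate the electron-rich arylsilane.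

Step 5
Reactants: 10 4-methoxybenzyl alcohol; 11 1-bromo-3-methylbut-2-ene
Product: 12 1-methoxy-4-{[(3-methylbut-2-en-1-yl)oxy]methyl}benzene
Conditions: NaH, THF, 0 °C; 11, n-Bu4NI (cat.), rt
Reagents that add atoms: none
Why: Williamson ether synthesis: the sodium alkoxide displaces bromide at the primary allylic carbon (SN2) without allylic transposition.

Step 6
Reactants: 9 3,5-bis(methoxymethoxy)-2-(trimethylsilyl)phenyl trifluoromethanesulfonate; 12 1-methoxy-4-{[(3-methylbut-2-en-1-yl)oxy]methyl}benzene
Product: 15 1-[(4-methoxybenzyl)oxy]-3,5-bis(methoxymethoxy)-2-(2-methylbut-3-en-2-yl)benzene, via benzyne 13 (not isolated), via oxonium zwitterion 14 (not isolated)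
Conditions: n-Bu4N[Ph3SiF2] (TBAT), 12 (5 equiv), PhMe, 4 Å MS, rt → 50 °C
Reagents that add atoms: none
Why: Proposed new method: fluoride attacks silicon of 9 and triflate leaves to give aryne 13, whose C1≡C2 bond is polarised by the inductively withdrawing methoxymethoxy group on C3, so the ether oxygen of 12 adds at C1 (future C8a, remote from that group) and the in-plane aryl anion of zwitterion 14 sits at C2 (future C8). The anion then attacks the dimethyl-substituted γ-carbon of the O-prenyl group through a six-membered SN2′ transition state, the neutral aryl 4-methoxybenzyl ether acting as leaving group, which forms C8a–O and the C8–quaternary carbon bond and cancels both charges at or near room temperature. The closest known reaction types are the aryne aza-Claisen reaction of tertiary allylamines, allyl transfer in adducts of arynes with allyl sulfides, and the cleavage of dialkyl and cyclic ethers by arynes through oxonium betaines, in which β-hydrogen abstraction passes through the same six-membered geometry. No ring is closed and no stereocenter is formed. The step needs regioselective addition, secured by the 3-alkoxy group of the aryne, and chemoselectivity for allyl transfer over benzylic proton transfer, benzyl shift and external protonation, secured by the six-membered geometry, by a medium free of proton sources and of competing ether solvents (anhydrous silicate fluoride, toluene, molecular sieves) and by an excess of 12 that should also outcompete fluoride addition and the aryne ene reaction at the prenyl double bond.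

Step 7
Reactants: 15 1-[(4-methoxybenzyl)oxy]-3,5-bis(methoxymethoxy)-2-(2-methylbut-3-en-2-yl)benzene
Product: 16 3,5-bis(methoxymethoxy)-2-(2-methylbut-3-en-2-yl)phenol
Conditions: DDQ, CH2Cl2/pH 7 phosphate buffer, 0 °C → rt
Reagents that add atoms: none
Why: Oxidative debenzylation: DDQ abstracts hydride from the benzylic CH2 activated by the para-methoxy group and water cleaves the oxocarbenium ion, while the buffered medium leaves the acetals and the monosubstituted alkene untouched.

Step 8
Reactants: 16 3,5-bis(methoxymethoxy)-2-(2-methylbut-3-en-2-yl)phenol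
Product: 18 2-hydroxy-4,6-bis(methoxymethoxy)-3-(2-methylbut-3-en-2-yl)benzaldehyde, via hydroxymethylphenol 17 (not isolated)
Conditions: MgCl2, Et3N, (CH2O)n, MeCN, reflux
Reagents that add atoms: paraformaldehyde (as formaldehyde), C=O
Why: Magnesium-mediated ortho-formylation (Casnati–Skattebøl reaction): the magnesium phenoxide delivers formaldehyde only to the single free ortho carbon C4a (C8 is substituted; the para carbon C6 is out of reach) and the resulting hydroxymethyl compound is oxidised to the aldehyde by a second formaldehyde through hydride transfer, all under basic conditions.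

Step 9
Reactants: 18 2-hydroxy-4,6-bis(methoxymethoxy)-3-(2-methylbut-3-en-2-yl)benzaldehyde
Product: 19 racemic 1-[2-hydroxy-4,6-bis(methoxymethoxy)-3-(2-methylbut-3-en-2-yl)phenyl]ethan-1-ol
Conditions: MeMgBr (3 equiv), THF, –20 → 0 °C; aq NH4Cl
Reagents that add atoms: methylmagnesium bromide, C[Mg]Br
Why: Grignard addition to the aldehyde after deprotonation of the phenol; the carbinol stereocenter is formed without control (racemic) and is erased in step 10.

Step 10
Reactants: 19 racemic 1-[2-hydroxy-4,6-bis(methoxymethoxy)-3-(2-methylbut-3-en-2-yl)phenyl]ethan-1-ol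
Product: 20 1-[2-hydroxy-4,6-bis(methoxymethoxy)-3-(2-methylbut-3-en-2-yl)phenyl]ethan-1-one
Conditions: MnO2 (activated, excess), CH2Cl2, rt
Reagents that add atoms: none
Why: Selective heterogeneous oxidation of the benzylic alcohol by MnO2 under neutral conditions should give the hydrogen-bonded ortho-hydroxy aryl ketone and spare acetals and alkene.

Step 11
Reactants: 20 1-[2-hydroxy-4,6-bis(methoxymethoxy)-3-(2-methylbut-3-en-2-yl)phenyl]ethan-1-one; 21 4-methoxybenzaldehyde
Product: 22 (E)-1-[2-hydroxy-4,6-bis(methoxymethoxy)-3-(2-methylbut-3-en-2-yl)phenyl]-3-(4-methoxyphenyl)prop-2-en-1-one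
Conditions: KOH, EtOH/H2O, rt
Reagents that add atoms: none
Why: Claisen–Schmidt aldol condensation of the methyl ketone enolate with the non-enolisable aldehyde and E1cB dehydration give the thermodynamically favoured E-enone.

Step 12
Reactants: 22 (E)-1-[2-hydroxy-4,6-bis(methoxymethoxy)-3-(2-methylbut-3-en-2-yl)phenyl]-3-(4-methoxyphenyl)prop-2-en-1-one
Product: 25 3-hydroxy-2-(4-methoxyphenyl)-5,7-bis(methoxymethoxy)-8-(2-methylbut-3-en-2-yl)-4H-chromen-4-one, via chalcone epoxide 23 (not isolated), via trans-dihydroflavonol 24 (not isolated)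
Conditions: 30% aq H2O2, NaOH, MeOH, 0 °C → rt
Reagents that add atoms: hydrogen peroxide, OO
Why: Algar–Flynn–Oyamada oxidation: hydroperoxide epoxidises only the electron-poor enone, the phenoxide on C8a opens the epoxide at the benzylic β-carbon (six-membered closure favoured by the electron-rich 4-methoxyphenyl group) to the trans-dihydroflavonol, whose two transient stereocenters disappear on in situ oxidation to the flavonol.

Step 13
Reactants: 25 3-hydroxy-2-(4-methoxyphenyl)-5,7-bis(methoxymethoxy)-8-(2-methylbut-3-en-2-yl)-4H-chromen-4-one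
Product: 26 3,5,7-trihydroxy-2-(4-methoxyphenyl)-8-(2-methylbut-3-en-2-yl)-4H-chromen-4-one
Conditions: 3 M aq HCl, MeOH, 45 °C
Reagents that add atoms: none
Why: Acid-catalysed methanolysis of the two methoxymethyl acetals; under dilute acid at mild temperature the monosubstituted alkene on a quaternary carbon should resist protonation, so the 7-hydroxyl does not cyclise onto it.

Compound list
1 | phloroglucinol (benzene-1,3,5-triol) | Oc1cc(O)cc(O)c1 | starting material
2 | 3,5-bis(methoxymethoxy)phenol | COCOc1cc(O)cc(OCOC)c1 | intermediate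
3 | 3,5-bis(methoxymethoxy)phenyl N-isopropylcarbamate | CC(C)NC(=O)Oc1cc(OCOC)cc(OCOC)c1 | intermediate
4 | 3,5-bis(methoxymethoxy)phenyl N-(tert-butyldimethylsilyl)-N-isopropylcarbamate | CC(C)N(C(=O)Oc1cc(OCOC)cc(OCOC)c1)[Si](C)(C)C(C)(C)C | intermediate (not isolated)
5 | [2-{[(tert-butyldimethylsilyl)(isopropyl)carbamoyl]oxy}-4,6-bis(methoxymethoxy)phenyl]lithium | CC(C)N(C(=O)Oc1cc(OCOC)cc(OCOC)c1[Li])[Si](C)(C)C(C)(C)C | intermediate (not isolated)
6 | 3,5-bis(methoxymethoxy)-2-(trimethylsilyl)phenyl N-(tert-butyldimethylsilyl)-N-isopropylcarbamate | CC(C)N(C(=O)Oc1cc(OCOC)cc(OCOC)c1[Si](C)(C)C)[Si](C)(C)C(C)(C)C | intermediate (not isolated)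
7 | 3,5-bis(methoxymethoxy)-2-(trimethylsilyl)phenyl N-isopropylcarbamate | CC(C)NC(=O)Oc1cc(OCOC)cc(OCOC)c1[Si](C)(C)C | intermediate
8 | 3,5-bis(methoxymethoxy)-2-(trimethylsilyl)phenol | COCOc1cc(O)c([Si](C)(C)C)c(OCOC)c1 | intermediate (not isolated)
9 | 3,5-bis(methoxymethoxy)-2-(trimethylsilyl)phenyl trifluoromethanesulfonate | COCOc1cc(OCOC)c([Si](C)(C)C)c(OS(=O)(=O)C(F)(F)F)c1 | intermediate
10 | 4-methoxybenzyl alcohol | COc1ccc(CO)cc1 | starting material
11 | 1-bromo-3-methylbut-2-ene | CC(C)=CCBr | starting material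
12 | 1-methoxy-4-{[(3-methylbut-2-en-1-yl)oxy]methyl}benzene | COc1ccc(COCC=C(C)C)cc1 | intermediate
13 | 3,5-bis(methoxymethoxy)benzyne (1,2-didehydro-3,5-bis(methoxymethoxy)benzene) | COCOC1=CC#CC(OCOC)=C1 | intermediate (not isolated)
14 | 2-[(4-methoxybenzyl)(3-methylbut-2-en-1-yl)oxonio]-4,6-bis(methoxymethoxy)benzen-1-ide (zwitterion) | COCOc1cc(OCOC)[c-]c([O+](Cc2ccc(OC)cc2)CC=C(C)C)c1 | intermediate (not isolated)
15 | 1-[(4-methoxybenzyl)oxy]-3,5-bis(methoxymethoxy)-2-(2-methylbut-3-en-2-yl)benzene | C=CC(C)(C)c1c(OCc2ccc(OC)cc2)cc(OCOC)cc1OCOC | intermediate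
16 | 3,5-bis(methoxymethoxy)-2-(2-methylbut-3-en-2-yl)phenol | C=CC(C)(C)c1c(O)cc(OCOC)cc1OCOC | intermediate
17 | 2-(hydroxymethyl)-3,5-bis(methoxymethoxy)-6-(2-methylbut-3-en-2-yl)phenol | C=CC(C)(C)c1c(O)c(CO)c(OCOC)cc1OCOC | intermediate (not isolated)
18 | 2-hydroxy-4,6-bis(methoxymethoxy)-3-(2-methylbut-3-en-2-yl)benzaldehyde | C=CC(C)(C)c1c(O)c(C=O)c(OCOC)cc1OCOC | intermediate
19 | racemic 1-[2-hydroxy-4,6-bis(methoxymethoxy)-3-(2-methylbut-3-en-2-yl)phenyl]ethan-1-ol | C=CC(C)(C)c1c(O)c(C(C)O)c(OCOC)cc1OCOC | intermediate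
20 | 1-[2-hydroxy-4,6-bis(methoxymethoxy)-3-(2-methylbut-3-en-2-yl)phenyl]ethan-1-one | C=CC(C)(C)c1c(O)c(C(C)=O)c(OCOC)cc1OCOC | intermediate
21 | 4-methoxybenzaldehyde | COc1ccc(C=O)cc1 | starting material
22 | (E)-1-[2-hydroxy-4,6-bis(methoxymethoxy)-3-(2-methylbut-3-en-2-yl)phenyl]-3-(4-methoxyphenyl)prop-2-en-1-one | C=CC(C)(C)c1c(O)c(C(=O)/C=C/c2ccc(OC)cc2)c(OCOC)cc1OCOC | intermediate
23 | racemic trans-[2-hydroxy-4,6-bis(methoxymethoxy)-3-(2-methylbut-3-en-2-yl)phenyl][3-(4-methoxyphenyl)oxiran-2-yl]methanone (one enantiomer drawn) | C=CC(C)(C)c1c(O)c(C(=O)[C@@H]2O[C@H]2c2ccc(OC)cc2)c(OCOC)cc1OCOC | intermediate (not isolated)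
24 | racemic trans-3-hydroxy-2-(4-methoxyphenyl)-5,7-bis(methoxymethoxy)-8-(2-methylbut-3-en-2-yl)chroman-4-one (one enantiomer drawn) | C=CC(C)(C)c1c(OCOC)cc(OCOC)c2c1O[C@H](c1ccc(OC)cc1)[C@@H](O)C2=O | intermediate (not isolated)
25 | 3-hydroxy-2-(4-methoxyphenyl)-5,7-bis(methoxymethoxy)-8-(2-methylbut-3-en-2-yl)-4H-chromen-4-one | C=CC(C)(C)c1c(OCOC)cc(OCOC)c2c(=O)c(O)c(-c3ccc(OC)cc3)oc12 | intermediate
26 | 3,5,7-trihydroxy-2-(4-methoxyphenyl)-8-(2-methylbut-3-en-2-yl)-4H-chromen-4-one | C=CC(C)(C)c1c(O)cc(O)c2c(=O)c(O)c(-c3ccc(OC)cc3)oc12 | target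

Total step count: 13.
Longest linear sequence: 12 steps (steps 1 to 4 and 6 to 13, from phloroglucinol); step 5 is a one-step side branch.

Steps most likely to fail

1. Step 6 (Proposed new method). The ether oxygen may be too weak a nucleophile, so that the aryne is lost to an ene reaction at the prenyl double bond, to fluoride addition or to self-condensation. The zwitterion may also shift a benzylic proton or be protonated before the allyl group is transferred. The fallback uses known chemistry, the aromatic Claisen rearrangement. It sets out from phenol 2, which is O-alkylated with bromide 11 (K2CO3, acetone, reflux) to 1,3-bis(methoxymethoxy)-5-[(3-methylbut-2-en-1-yl)oxy]benzene F1. Heating F1 in N,N-diethylaniline at about 190 °C should move the allyl group with inversion to the ortho carbon (both ortho carbons are equivalent) through 3,5-bis(methoxymethoxy)-6-(2-methylbut-3-en-2-yl)cyclohexa-2,4-dien-1-one F2, which is not isolated and tautomerises to phenol 16. The route is rejoined there at step 8.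

2. Step 12. The methoxymethoxy group next to the carbonyl twists it out of plane, which may favour five-membered closure at the α-carbon and divert the oxidation to an aurone; alkaline peroxide may also degrade the flavonol. The fallback sets out from chalcone 22, which is cyclised by oxa-Michael addition (NaOAc, EtOH, reflux) to racemic 2-(4-methoxyphenyl)-5,7-bis(methoxymethoxy)-8-(2-methylbut-3-en-2-yl)chroman-4-one F3. Dehydrogenation with DDQ (dioxane, reflux) should give 2-(4-methoxyphenyl)-5,7-bis(methoxymethoxy)-8-(2-methylbut-3-en-2-yl)-4H-chromen-4-one F4. Deprotonation at C3 with LiN(i-Pr)2 (THF, –78 °C) gives [2-(4-methoxyphenyl)-5,7-bis(methoxymethoxy)-8-(2-methylbut-3-en-2-yl)-4-oxo-4H-chromen-3-yl]lithium F5, which is not isolated and is trapped with B(OMe)3 as the lithium trimethoxy(4-oxo-4H-chromen-3-yl)borate F6, also not isolated. Oxidation of the C–B bond with H2O2/AcOH should give flavonol 25, where the route is rejoined at step 13.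

3. Step 3. The silyl triflate may cleave a methoxymethyl acetal before it silylates nitrogen, or deprotonation may take place between the two acetal oxygens instead of beside the carbamate. The fallback sets out from phenol 2, which is converted (NaH, ClC(O)NEt2, THF) to 3,5-bis(methoxymethoxy)phenyl N,N-diethylcarbamate F7, a stronger director that needs no Lewis acid. s-BuLi/TMEDA (THF, –78 °C) gives [2-(diethylcarbamoyloxy)-4,6-bis(methoxymethoxy)phenyl]lithium F8, which is not isolated and is quenched with Me3SiCl to 3,5-bis(methoxymethoxy)-2-(trimethylsilyl)phenyl N,N-diethylcarbamate F9. LiAlH4 (THF, reflux) removes the carbamate reductively to give silylphenol 8, isolated this time, and PhNTf2/DBU (MeCN, rt) converts 8 to triflate 9, where the route is rejoined at step 6.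

Further compounds
F1 | step 6 | 1,3-bis(methoxymethoxy)-5-[(3-methylbut-2-en-1-yl)oxy]benzene | COCOc1cc(OCC=C(C)C)cc(OCOC)c1
F2 | step 6 | racemic 3,5-bis(methoxymethoxy)-6-(2-methylbut-3-en-2-yl)cyclohexa-2,4-dien-1-one (not isolated) | C=CC(C)(C)C1C(=O)C=C(OCOC)C=C1OCOC
F3 | step 12 | racemic 2-(4-methoxyphenyl)-5,7-bis(methoxymethoxy)-8-(2-methylbut-3-en-2-yl)chroman-4-one | C=CC(C)(C)c1c(OCOC)cc(OCOC)c2c1OC(c1ccc(OC)cc1)CC2=O
F4 | step 12 | 2-(4-methoxyphenyl)-5,7-bis(methoxymethoxy)-8-(2-methylbut-3-en-2-yl)-4H-chromen-4-one | C=CC(C)(C)c1c(OCOC)cc(OCOC)c2c(=O)cc(-c3ccc(OC)cc3)oc12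
F5 | step 12 | [2-(4-methoxyphenyl)-5,7-bis(methoxymethoxy)-8-(2-methylbut-3-en-2-yl)-4-oxo-4H-chromen-3-yl]lithium (not isolated) | C=CC(C)(C)c1c(OCOC)cc(OCOC)c2c(=O)c([Li])c(-c3ccc(OC)cc3)oc12
F6 | step 12 | lithium trimethoxy[2-(4-methoxyphenyl)-5,7-bis(methoxymethoxy)-8-(2-methylbut-3-en-2-yl)-4-oxo-4H-chromen-3-yl]borate (not isolated) | C=CC(C)(C)c1c(OCOC)cc(OCOC)c2c(=O)c([B-](OC)(OC)OC)c(-c3ccc(OC)cc3)oc12.[Li+]
F7 | step 3 | 3,5-bis(methoxymethoxy)phenyl N,N-diethylcarbamate | CCN(CC)C(=O)Oc1cc(OCOC)cc(OCOC)c1
F8 | step 3 | [2-(diethylcarbamoyloxy)-4,6-bis(methoxymethoxy)phenyl]lithium (not isolated) | CCN(CC)C(=O)Oc1cc(OCOC)cc(OCOC)c1[Li]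
F9 | step 3 | 3,5-bis(methoxymethoxy)-2-(trimethylsilyl)phenyl N,N-diethylcarbamate | CCN(CC)C(=O)Oc1cc(OCOC)cc(OCOC)c1[Si](C)(C)C
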